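**Plan**

- Retrosynthesis: the C3–O ester bond is cut first (Mitsunobu, with inversion) to give a 3β-hydroxy decalin with the 8,9-diol masked as an acetonide and a (2Z,5R)-5-angeloyloxyhex-2-enoic acid. The isopropenyl group is read as a methylenated acetyl group, and ring B is then cut at C5–C6 and C7–C8 in one retro-Giese/retro-aldol operation, giving a ring A aldehyde with an exocyclic C5=C14 methylene and but-3-en-2-one. C9–C10 is cut by a retro glyoxylate-ene reaction.
- Enabling feature: in ring B (C5–C10) the C8 hydroxyl is β to C11 on C7, an aldol retron. The quaternary C5 with its methyl C14 is the Markovnikov hydrogen-atom adduct of a C5=C14 methylene, so a tertiary C5 radical sits 1,3 to C7 through C6.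
- Forward: ring A comes from 2-methylcyclohex-2-en-1-one. The ene reaction adds C9/C8 and creates the exocyclic C5=C14 alkene. The annulation with the four-carbon enone closes ring B, followed by methylenation, esterification and deprotection.
- Stereochemistry: C3 by CBS reduction (inverted later in the Mitsunobu step); C4 by hydroboration anti to the silyloxy group; C10 by the alkene face and C9 by the (R)-BINOL/TiCl2(OiPr)2 catalyst in the ene step; C5, C7 and C8 in the annulation. The side-chain carbinol comes from (R)-pent-4-yn-2-ol, and the two Z alkenes from angelic acid and a Lindlar reduction.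

Key step: step 10

Assumption: eremophilane numbering is used (ring A = C1–C5, C10; ring B = C5–C10; C11–C13 on C7; C14 = methyl on C5; C15 = methyl on C4); β is the face of the C5 methyl group, and in all decalin compounds the C4 methyl, the C5 methyl and the C7 substituent are β; TBS = tert-butyldimethylsilyl.

**Route**

Step 1
Reactants: 1 2-methylcyclohex-2-en-1-one
Product: 2 (1S)-2-methylcyclohex-2-en-1-ol
Conditions: (R)-2-methyl-CBS-oxazaborolidine (cat.), BH3·SMe2, THF, −20 °C
Reagents that add atoms: none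
Why: Corey–Bakshi–Shibata reduction, in which the 2-methylalkenyl arm acts as the large group so that the (R)-catalyst should deliver hydride to give the (S)-carbinol (C3, 3β-oxygen) by 1,2-reduction only.

Step 2
Reactants: 2 (1S)-2-methylcyclohex-2-en-1-ol
Product: 3 tert-butyldimethyl{[(1S)-2-methylcyclohex-2-en-1-yl]oxy}silane
Conditions: TBSCl, imidazole, DMF, rt
Reagents that add atoms: tert-butyldimethylsilyl chloride, CC(C)(C)[Si](C)(C)Cl
Why: Standard silylation of a secondary allylic alcohol, which also installs the bulky allylic group that directs the next step.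

Step 3
Reactants: 3 tert-butyldimethyl{[(1S)-2-methylcyclohex-2-en-1-yl]oxy}silane
Product: 5 (1S,2R,3S)-3-(TBS-oxy)-2-methylcyclohexan-1-ol, via B-alkyl-9-BBN adduct 4 (not isolated)
Conditions: 9-BBN dimer, THF, 65 °C; then NaOH, H2O2, 0 °C to rt
Reagents that add atoms: hydrogen peroxide, OO
Why: Hydroboration–oxidation, in which boron goes to the less substituted alkene carbon (C5) and H to C4 in a syn addition on the face anti to the pseudoaxial allylic OTBS group, so the C4 methyl ends cis to the C3 oxygen, and oxidation proceeds with retention.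

Step 4
Reactants: 5 (1S,2R,3S)-3-(TBS-oxy)-2-methylcyclohexan-1-ol
Product: 6 (2S,3S)-3-(TBS-oxy)-2-methylcyclohexan-1-one
Conditions: Dess–Martin periodinane, CH2Cl2, 0 °C to rt
Reagents that add atoms: none
Why: Dess–Martin oxidation under near-neutral conditions should give the ketone without epimerising the α-methyl centre (C4) or eliminating the β-silyloxy group.

Step 5
Reactants: 6 (2S,3S)-3-(TBS-oxy)-2-methylcyclohexan-1-one
Product: 8 (5S,6S)-5-(TBS-oxy)-6-methylcyclohex-1-en-1-yl trifluoromethanesulfonate, via lithium enolate 7 (not isolated)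
Conditions: LiN(iPr)2, THF, −78 °C; then PhNTf2, −78 to 0 °C
Reagents that add atoms: N-phenylbis(trifluoromethanesulfonimide), O=S(=O)(N(c1ccccc1)S(=O)(=O)C(F)(F)F)C(F)(F)F
Why: Kinetic deprotonation at the less substituted α-carbon (C10) followed by O-triflation fixes the enol triflate on the C5=C10 side and leaves the C4 stereocentre untouched.

Step 6
Reactants: 8 (5S,6S)-5-(TBS-oxy)-6-methylcyclohex-1-en-1-yl trifluoromethanesulfonate
Product: 9 tert-butyl{[(1S,2R)-2,3-dimethylcyclohex-3-en-1-yl]oxy}dimethylsilane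
Conditions: MeMgBr, Fe(acac)3 (cat.), THF/NMP, −30 to 0 °C
Reagents that add atoms: methylmagnesium bromide, C[Mg]Br
Why: Iron-catalysed Kumada-type cross-coupling of an alkenyl triflate with a methyl Grignard reagent, which replaces OTf by CH3 (C14) without moving the C5=C10 double bond.

Step 7
Reactants: 9 tert-butyl{[(1S,2R)-2,3-dimethylcyclohex-3-en-1-yl]oxy}dimethylsilane; 10 ethyl glyoxylate
Product: 11 ethyl (2R)-2-hydroxy-2-[(1S,3R,4S)-4-(TBS-oxy)-3-methyl-2-methylidenecyclohexyl]acetate
Conditions: (R)-BINOL/TiCl2(OiPr)2 (cat.), 4 Å MS, CH2Cl2, −30 to 0 °C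
Reagents that add atoms: none
Why: Catalytic asymmetric carbonyl-ene (glyoxylate-ene) reaction, in which the enophile bonds to C10 on the α face anti to the pseudoaxial C4 methyl group, hydrogen is taken from the C14 methyl (cis to the alkenyl hydrogen) to form the exocyclic C5=C14 alkene, and the (R)-BINOL/TiCl2(OiPr)2 Lewis acid fixes the glyoxylate face (9R) in the usual endo-ester transition state.

Step 8
Reactants: 11 ethyl (2R)-2-hydroxy-2-[(1S,3R,4S)-4-(TBS-oxy)-3-methyl-2-methylidenecyclohexyl]acetate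
Product: 12 ethyl (2R)-2-(TBS-oxy)-2-[(1S,3R,4S)-4-(TBS-oxy)-3-methyl-2-methylidenecyclohexyl]acetate
Conditions: TBSOTf, 2,6-lutidine, CH2Cl2, −78 to 0 °C
Reagents that add atoms: tert-butyldimethylsilyl trifluoromethanesulfonate, CC(C)(C)[Si](C)(C)OS(=O)(=O)C(F)(F)F
Why: Silyl triflate/lutidine silylation protects the hindered α-hydroxy ester so that the α-oxygenated aldehyde can be released without self-condensation.

Step 9
Reactants: 12 ethyl (2R)-2-(TBS-oxy)-2-[(1S,3R,4S)-4-(TBS-oxy)-3-methyl-2-methylidenecyclohexyl]acetate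
Product: 13 (2R)-2-(TBS-oxy)-2-[(1S,3R,4S)-4-(TBS-oxy)-3-methyl-2-methylidenecyclohexyl]acetaldehyde
Conditions: iBu2AlH, CH2Cl2, −78 °C; aq. potassium sodium tartrate (KNaC4H4O6) work-up
Reagents that add atoms: none
Why: Partial reduction of an α-silyloxy ester by iBu2AlH at low temperature should stop at the aldehyde through the stable O-aluminated hemiacetal RCH(OEt)OAl(iBu)2, without touching the alkene or C9.

Step 10
Reactants: 13 (2R)-2-(TBS-oxy)-2-[(1S,3R,4S)-4-(TBS-oxy)-3-methyl-2-methylidenecyclohexyl]acetaldehyde; 14 but-3-en-2-one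
Product: 17 3β,9β-bis(TBS-oxy)-8β-hydroxy-10βH-12-noreremophilan-11-one, via tertiary C5 radical 15 (not isolated), via Fe(acac)2-bound enolate 16 (not isolated)
Conditions: Fe(acac)3 (cat.), PhSiH3, 14 (excess), EtOH/(CH2OH)2, 0 °C to rt
Reagents that add atoms: none
Why: Fe(acac)3/PhSiH3 forms the iron hydride (acac)2FeH, which transfers a hydrogen atom to C14 of the 1,1-disubstituted C5=C14 alkene (Mukaiyama-type, Markovnikov); the tertiary C5 radical 15 adds to the β-carbon of 14 (Giese addition, bond C5–C6), the resulting α-keto radical is reduced to the Fe(acac)2-bound enolate 16 (radical–polar crossover), and C7 of 16 adds to the C8 aldehyde (bond C7–C8). The closest known reaction type is the hydrogen-atom-transfer-initiated radical–polar crossover annulation of alkenyl aldehydes with enones (Giese addition followed by intramolecular aldol addition). Ring B is the only ring closed, by a 6-(enolexo)-exo-trig aldol addition through a chair transition state. C5 is controlled by the C4 methyl group, which sits axial next to the planar radical centre (A(1,2) strain with the C5 methyl; the 3β-OTBS group and the C10 side chain are equatorial) and blocks the β face, so C6 enters anti to it and cis to the C10 side chain, as the cis ring fusion requires. C8 is controlled by the C9 silyloxy group, which is equatorial in the closing chair and therefore anti to the incoming C7 (Felkin–Anh), placing the C8 oxygen axial (β); C7 is set by the equatorial acetyl group in the same chair, which is also the thermodynamic epimer. The step needs hydrogen atom transfer to the electron-rich alkene in the presence of 14 and the aldehyde, and Giese addition faster than 1,5-hydrogen transfer from the formyl group; the nucleophilic tertiary radical, the polarity-matched acceptor and the excess of 14 should secure both.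

Step 11
Reactants: 17 3β,9β-bis(TBS-oxy)-8β-hydroxy-10βH-12-noreremophilan-11-one
Product: 18 3β,8β,9β-trihydroxy-10βH-12-noreremophilan-11-one
Conditions: HF·pyridine, THF, 0 °C to rt
Reagents that add atoms: none
Why: Fluoride-mediated desilylation under mildly acidic conditions removes both silyl ethers while avoiding base-induced retro-aldol cleavage of the β-hydroxy ketone.

Step 12
Reactants: 18 3β,8β,9β-trihydroxy-10βH-12-noreremophilan-11-one
Product: 19 3β-hydroxy-8β,9β-(isopropylidenedioxy)-10βH-12-noreremophilan-11-one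
Conditions: 2,2-dimethoxypropane, PPTS (cat.), acetone, rt
Reagents that add atoms: 2,2-dimethoxypropane, COC(C)(C)OC
Why: Acetonide formation is selective for the cis-8,9-diol (five-membered dioxolane), which leaves the isolated C3 hydroxyl free and removes the free β-hydroxyl before the basic olefination.

Step 13
Reactants: 19 3β-hydroxy-8β,9β-(isopropylidenedioxy)-10βH-12-noreremophilan-11-one
Product: 20 8β,9β-(isopropylidenedioxy)-10βH-eremophil-11-en-3β-ol
Conditions: Ph3PCH3Br, KOtBu (excess), THF, 0 °C to rt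
Reagents that add atoms: methyltriphenylphosphonium bromide, C[P+](c1ccccc1)(c1ccccc1)c1ccccc1.[Br-]
Why: Wittig methylenation of the methyl ketone gives the isopropenyl group; the equatorial C7 centre is already the thermodynamic epimer, and the potassium C3 alkoxide formed by the excess ylide is inert.

Step 14
Reactants: 21 (2R)-pent-4-yn-2-ol; 22 angelic acid
Product: 24 (2R)-pent-4-yn-2-yl (2Z)-2-methylbut-2-enoate, via mixed anhydride 23 (not isolated)
Conditions: 2,4,6-trichlorobenzoyl chloride, Et3N, toluene, rt; then 21, DMAP, rt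
Reagents that add atoms: none
Why: Yamaguchi esterification through the mixed anhydride acylates the secondary alcohol with retention at the carbinol centre and is the usual way to keep the angelate Z geometry.

Step 15
Reactants: 24 (2R)-pent-4-yn-2-yl (2Z)-2-methylbut-2-enoate
Product: 26 (5R)-5-{[(2Z)-2-methylbut-2-enoyl]oxy}hex-2-ynoic acid, via caesium alkynoate 25 (not isolated)
Conditions: AgI (cat.), Cs2CO3, CO2 (1 atm), DMF, 50 °C; then aq. HCl
Reagents that add atoms: carbon dioxide, O=C=O
Why: Silver-catalysed C–H carboxylation of a terminal alkyne with CO2 proceeds through the silver acetylide RC≡CAg under carbonate base and should therefore tolerate the angelate ester.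

Step 16
Reactants: 26 (5R)-5-{[(2Z)-2-methylbut-2-enoyl]oxy}hex-2-ynoic acid
Product: 27 (2Z,5R)-5-{[(2Z)-2-methylbut-2-enoyl]oxy}hex-2-enoic acid
Conditions: H2 (1 atm), Pd/CaCO3 poisoned with Pb(OAc)2 (Lindlar catalyst), quinoline, EtOAc, rt
Reagents that add atoms: none
Why: Lindlar semihydrogenation adds H2 syn to the alkyne to give the Z-enoic acid and leaves the trisubstituted angelate alkene untouched.

Step 17
Reactants: 20 8β,9β-(isopropylidenedioxy)-10βH-eremophil-11-en-3β-ol; 27 (2Z,5R)-5-{[(2Z)-2-methylbut-2-enoyl]oxy}hex-2-enoic acid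
Product: 28 8β,9β-(isopropylidenedioxy)-10βH-eremophil-11-en-3α-yl (2Z,5R)-5-{[(2Z)-2-methylbut-2-enoyl]oxy}hex-2-enoate
Conditions: PPh3, DIAD, toluene, 0 °C to rt
Reagents that add atoms: none
Why: Mitsunobu esterification, in which the carboxylate displaces the alkoxyphosphonium of the axial 3β-alcohol with inversion to give the equatorial 3α-ester, relieving the syn-axial interaction with the C5 methyl group under neutral conditions that spare both Z alkenes.

Step 18
Reactants: 28 8β,9β-(isopropylidenedioxy)-10βH-eremophil-11-en-3α-yl (2Z,5R)-5-{[(2Z)-2-methylbut-2-enoyl]oxy}hex-2-enoate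
Product: 29 CNP0395983.1
Conditions: AcOH/H2O (4:1), 40 °C
Reagents that add atoms: none
Why: Mild acid hydrolysis of the dioxolane releases the cis-8,9-diol under conditions that should not cleave or isomerise the two unsaturated esters or the isopropenyl group.

**Compound list**

1 | 2-methylcyclohex-2-en-1-one | CC1=CCCCC1=O | starting material
2 | (1S)-2-methylcyclohex-2-en-1-ol | CC1=CCCC[C@@H]1O | intermediate
3 | tert-butyldimethyl{[(1S)-2-methylcyclohex-2-en-1-yl]oxy}silane | CC1=CCCC[C@@H]1O[Si](C)(C)C(C)(C)C | intermediate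
4 | 9-[(1S,2R,3S)-3-(TBS-oxy)-2-methylcyclohexyl]-9-borabicyclo[3.3.1]nonane | C[C@@H]1[C@@H](B2C3CCCC2CCC3)CCC[C@@H]1O[Si](C)(C)C(C)(C)C | intermediate (not isolated)
5 | (1S,2R,3S)-3-(TBS-oxy)-2-methylcyclohexan-1-ol | C[C@@H]1[C@@H](O)CCC[C@@H]1O[Si](C)(C)C(C)(C)C | intermediate
6 | (2S,3S)-3-(TBS-oxy)-2-methylcyclohexan-1-one | C[C@@H]1C(=O)CCC[C@@H]1O[Si](C)(C)C(C)(C)C | intermediate
7 | lithium (5S,6S)-5-(TBS-oxy)-6-methylcyclohex-1-en-1-olate | C[C@@H]1C(O[Li])=CCC[C@@H]1O[Si](C)(C)C(C)(C)C | intermediate (not isolated)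
8 | (5S,6S)-5-(TBS-oxy)-6-methylcyclohex-1-en-1-yl trifluoromethanesulfonate | C[C@@H]1C(OS(=O)(=O)C(F)(F)F)=CCC[C@@H]1O[Si](C)(C)C(C)(C)C | intermediate
9 | tert-butyl{[(1S,2R)-2,3-dimethylcyclohex-3-en-1-yl]oxy}dimethylsilane | C[C@@H]1C(C)=CCC[C@@H]1O[Si](C)(C)C(C)(C)C | intermediate
10 | ethyl glyoxylate (ethyl 2-oxoacetate) | CCOC(=O)C=O | starting material
11 | ethyl (2R)-2-hydroxy-2-[(1S,3R,4S)-4-(TBS-oxy)-3-methyl-2-methylidenecyclohexyl]acetate | C=C1[C@@H](C)[C@@H](O[Si](C)(C)C(C)(C)C)CC[C@@H]1[C@@H](O)C(=O)OCC | intermediate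
12 | ethyl (2R)-2-(TBS-oxy)-2-[(1S,3R,4S)-4-(TBS-oxy)-3-methyl-2-methylidenecyclohexyl]acetate | C=C1[C@@H](C)[C@@H](O[Si](C)(C)C(C)(C)C)CC[C@@H]1[C@@H](O[Si](C)(C)C(C)(C)C)C(=O)OCC | intermediate
13 | (2R)-2-(TBS-oxy)-2-[(1S,3R,4S)-4-(TBS-oxy)-3-methyl-2-methylidenecyclohexyl]acetaldehyde | C=C1[C@@H](C)[C@@H](O[Si](C)(C)C(C)(C)C)CC[C@@H]1[C@@H](O[Si](C)(C)C(C)(C)C)C=O | intermediate
14 | but-3-en-2-one (methyl vinyl ketone) | C=CC(C)=O | starting material
15 | tertiary C5 radical formed from 13 by hydrogen atom transfer to C14 | C[C]1[C@@H](C)[C@@H](O[Si](C)(C)C(C)(C)C)CC[C@@H]1[C@@H](O[Si](C)(C)C(C)(C)C)C=O | intermediate (not isolated)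
16 | Fe(acac)2-bound enolate of the Giese adduct (drawn as the enolate anion; C5 quaternary, C6 α) | CC([O-])=CC[C@]1(C)[C@@H](C)[C@@H](O[Si](C)(C)C(C)(C)C)CC[C@@H]1[C@@H](O[Si](C)(C)C(C)(C)C)C=O | intermediate (not isolated)
17 | 3β,9β-bis(TBS-oxy)-8β-hydroxy-10βH-12-noreremophilan-11-one (7β-acetyl cis-decalin) | CC(=O)[C@H]1C[C@@]2(C)[C@H](CC[C@H](O[Si](C)(C)C(C)(C)C)[C@@H]2C)[C@@H](O[Si](C)(C)C(C)(C)C)[C@H]1O | intermediate
18 | 3β,8β,9β-trihydroxy-10βH-12-noreremophilan-11-one | CC(=O)[C@H]1C[C@@]2(C)[C@H](CC[C@H](O)[C@@H]2C)[C@@H](O)[C@H]1O | intermediate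
19 | 3β-hydroxy-8β,9β-(isopropylidenedioxy)-10βH-12-noreremophilan-11-one | CC(=O)[C@H]1C[C@@]2(C)[C@H](CC[C@H](O)[C@@H]2C)[C@@H](OC3(C)C)[C@H]1O3 | intermediate
20 | 8β,9β-(isopropylidenedioxy)-10βH-eremophil-11-en-3β-ol | C=C(C)[C@H]1C[C@@]2(C)[C@H](CC[C@H](O)[C@@H]2C)[C@@H](OC3(C)C)[C@H]1O3 | intermediate
21 | (2R)-pent-4-yn-2-ol | C#CC[C@@H](C)O | starting material
22 | angelic acid, (2Z)-2-methylbut-2-enoic acid | C/C=C(/C)C(=O)O | starting material
23 | (2Z)-2-methylbut-2-enoic 2,4,6-trichlorobenzoic anhydride | C/C=C(/C)C(=O)OC(=O)c1c(Cl)cc(Cl)cc1Cl | intermediate (not isolated)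
24 | (2R)-pent-4-yn-2-yl (2Z)-2-methylbut-2-enoate | C#CC[C@@H](C)OC(=O)/C(C)=C\C | intermediate
25 | caesium (5R)-5-{[(2Z)-2-methylbut-2-enoyl]oxy}hex-2-ynoate | [Cs+].[O-]C(=O)C#CC[C@@H](C)OC(=O)/C(C)=C\C | intermediate (not isolated)
26 | (5R)-5-{[(2Z)-2-methylbut-2-enoyl]oxy}hex-2-ynoic acid | OC(=O)C#CC[C@@H](C)OC(=O)/C(C)=C\C | intermediate
27 | (2Z,5R)-5-{[(2Z)-2-methylbut-2-enoyl]oxy}hex-2-enoic acid | OC(=O)/C=C\C[C@@H](C)OC(=O)/C(C)=C\C | intermediate
28 | 8β,9β-(isopropylidenedioxy)-10βH-eremophil-11-en-3α-yl (2Z,5R)-5-{[(2Z)-2-methylbut-2-enoyl]oxy}hex-2-enoate | C=C(C)[C@H]1C[C@@]2(C)[C@H](CC[C@@H](OC(=O)/C=C\C[C@@H](C)OC(=O)/C(C)=C\C)[C@@H]2C)[C@@H](OC3(C)C)[C@H]1O3 | intermediate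
29 | CNP0395983.1, (1R,2R,4aS,5R,6S,7R,8aR)-5,6-dihydroxy-1,8a-dimethyl-7-(prop-1-en-2-yl)decahydronaphthalen-2-yl (2Z,5R)-5-{[(2Z)-2-methylbut-2-enoyl]oxy}hex-2-enoate | C=C(C)[C@H]1C[C@@]2(C)[C@H](CC[C@@H](OC(=O)/C=C\C[C@@H](C)OC(=O)/C(C)=C\C)[C@@H]2C)[C@@H](O)[C@H]1O | target

**Count and risks**

Total step count: 18. Longest linear sequence: 15 steps (steps 1–13, 17 and 18); the acid 27 is made in 3 steps (14–16).

Steps most likely to fail:

1. Step 10 (annulation). The radical addition at C5 may show poor facial selectivity. The C5 radical may also take the formyl hydrogen by 1,5-hydrogen transfer, or the enolate may be protonated before ring closure. The closing chair also has to carry the 3β-silyloxy group syn-axial to the C5 methyl, which may erode the aldol selectivity. Fallback: setting out from 13, a Morita–Baylis–Hillman reaction with 14 (DABCO) should form the C7–C8 bond first under Felkin–Anh control and give (4S,5R)-5-(TBS-oxy)-5-[(1S,3R,4S)-4-(TBS-oxy)-3-methyl-2-methylidenecyclohexyl]-4-hydroxy-3-methylidenepentan-2-one F1. An intramolecular reductive radical conjugate addition (Fe(acac)3, PhSiH3, EtOH) should then close ring B: hydrogen atom transfer to C14, 6-endo-trig attack of the tethered C5 radical on C6, and protonation at C7 to the equatorial epimer. The route is rejoined at 17.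

2. Step 7 (glyoxylate-ene). The catalyst and the substrate may be mismatched in their facial preferences, hydrogen may be taken from the ring C4–H instead of C14, or the trisubstituted alkene may react too slowly. Fallback: setting out from 6, the lithium enolate 7 is transmetalated with ClTi(OiPr)3 and added to 10 in a syn-selective aldol addition (axial attack at C10 trans to the C4 methyl) to give ethyl (2R)-2-hydroxy-2-[(1R,3S,4S)-4-(TBS-oxy)-3-methyl-2-oxocyclohexyl]acetate F2. Silylation (TBSOTf, 2,6-lutidine) gives ethyl (2R)-2-(TBS-oxy)-2-[(1R,3S,4S)-4-(TBS-oxy)-3-methyl-2-oxocyclohexyl]acetate F3. Non-basic Lombardo methylenation of the ring ketone (Zn, CH2Br2, TiCl4) rejoins the route at 12.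

3. Step 17 (Mitsunobu esterification). The activated axial alcohol may eliminate toward C2 or C4 through its anti-periplanar axial hydrogens, the hindered carbinol may fail to be activated, or the Z-enoate may isomerise. Fallback: setting out from 20, Dess–Martin oxidation gives 8β,9β-(isopropylidenedioxy)-10βH-eremophil-11-en-3-one F4. Reduction under thermodynamic control (SmI2, H2O, Et3N, THF) gives the equatorial alcohol 8β,9β-(isopropylidenedioxy)-10βH-eremophil-11-en-3α-ol F5. Yamaguchi acylation of F5 with 27 (retention at C3) rejoins the route at 28.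

**Further compounds**

F1 | step 10 | (4S,5R)-5-(TBS-oxy)-5-[(1S,3R,4S)-4-(TBS-oxy)-3-methyl-2-methylidenecyclohexyl]-4-hydroxy-3-methylidenepentan-2-one | C=C1[C@@H](C)[C@@H](O[Si](C)(C)C(C)(C)C)CC[C@@H]1[C@@H](O[Si](C)(C)C(C)(C)C)[C@H](C(=C)C(C)=O)O
F2 | step 7 | ethyl (2R)-2-hydroxy-2-[(1R,3S,4S)-4-(TBS-oxy)-3-methyl-2-oxocyclohexyl]acetate | O=C1[C@@H](C)[C@@H](O[Si](C)(C)C(C)(C)C)CC[C@@H]1[C@@H](O)C(=O)OCC
F3 | step 7 | ethyl (2R)-2-(TBS-oxy)-2-[(1R,3S,4S)-4-(TBS-oxy)-3-methyl-2-oxocyclohexyl]acetate | O=C1[C@@H](C)[C@@H](O[Si](C)(C)C(C)(C)C)CC[C@@H]1[C@@H](O[Si](C)(C)C(C)(C)C)C(=O)OCC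
F4 | step 17 | 8β,9β-(isopropylidenedioxy)-10βH-eremophil-11-en-3-one | C=C(C)[C@H]1C[C@@]2(C)[C@H](CCC(=O)[C@@H]2C)[C@@H](OC3(C)C)[C@H]1O3
F5 | step 17 | 8β,9β-(isopropylidenedioxy)-10βH-eremophil-11-en-3α-ol | C=C(C)[C@H]1C[C@@]2(C)[C@H](CC[C@@H](O)[C@@H]2C)[C@@H](OC3(C)C)[C@H]1O3
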